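**Retrosynthetic overview**
1. The bromide is made last from a C1 ketone: target ⇐ axial C1 alcohol (Appel, inversion) ⇐ bicyclic β-hydroxy ketone with C1 as carbonyl, C5 as tertiary carbinol and C4 as methylidene.
2. Key disconnection: both rings are opened at once by cutting C5–C10 and C2–C3. The acyclic precursor carries C10–C1–C2 as a ketone masked as its regiodefined silyl enol ether (nucleophilic at C10, then at C2) and C5–C4(=C15)–C3 as a 2-(bromomethyl)enone (electrophilic at C5, then at C3), tethered by C6–C9.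
3. Enabling feature: in ring A the two bonds lie opposite each other, and each three-carbon unit has a central carbon that can hold the activating group (C1 as carbonyl between C10 and C2; C4 with its methylidene between the carbinol C5 and C3). C5 and C10 are also the ring-fusion atoms, so the first bond closes ring B and the second ring A.
4. Precursor assembly: C5–C9 from 5,6-dihydro-2H-pyran-2-one with C7 set by rhodium-catalysed asymmetric 1,4-addition; triene by carboalumination/Negishi coupling; C10, C14, C1, C2 by Wittig olefination and conjugate reduction–silylation; C3, C4, C15 by addition of a 2-lithioallyl alkoxide to a Weinreb amide.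
5. Order of ring formation: ring B (aldol), then ring A (alkylation), both in the key step; no carbocycle exists before it.

Key step: step 12

Remark: positions are given in eudesmane numbering of the target (ring A = C1–C5 and C10, ring B = C5–C10, C14 = methyl on C10, C15 = methylidene carbon on C4, side chain on C7; α = face of the C5 hydroxyl, β = face of the C10 methyl), and the silyl enol ether is carried as a mixture of double-bond isomers that converge in step 12.

**Route**

Step 1
Reactants: 1 5,6-dihydro-2H-pyran-2-one; 2 potassium trifluoro(vinyl)borate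
Product: 3 (4R)-4-ethenyloxan-2-one
Conditions: [Rh(cod)2]BF4 (3 mol%), (R)-BINAP, toluene/H2O, 100 °C
Reagents that add atoms: none
Why: Hayashi–Miyaura rhodium-catalysed 1,4-addition of an alkenylboron reagent to the unsaturated lactone; the ligand controls the face of carbometalation and so sets C7, (R)-BINAP being chosen by analogy with the known sense for this ring system (the mirror-image ligand would serve otherwise).

Step 2
Reactants: 3 (4R)-4-ethenyloxan-2-one
Product: 4 (4R)-2-oxooxane-4-carbaldehyde
Conditions: O3, CH2Cl2, −78 °C; then PPh3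
Reagents that add atoms: ozone, [O-][O+]=O
Why: Ozonolysis with reductive work-up cleaves the only alkene to the aldehyde and leaves the lactone untouched.

Step 3
Reactants: 4 (4R)-2-oxooxane-4-carbaldehyde
Product: 6 methyl (3R)-3-ethynyl-5-hydroxypentanoate, via ethynyl lactone 5 (not isolated)
Conditions: dimethyl (1-diazo-2-oxopropyl)phosphonate, K2CO3, MeOH, 0 °C to rt
Reagents that add atoms: dimethyl (1-diazo-2-oxopropyl)phosphonate, COP(=O)(OC)C(=[N+]=[N-])C(C)=O; methanol, CO
Why: Ohira–Bestmann (Seyferth–Gilbert) homologation converts the aldehyde into the terminal alkyne at low temperature to limit epimerisation at C7, and the basic methanol should open the δ-lactone to the hydroxy ester, leaving C5 and C9 differentiated.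

Step 4
Reactants: 6 methyl (3R)-3-ethynyl-5-hydroxypentanoate
Product: 7 (3R)-3-ethynyl-5-hydroxy-N-methoxy-N-methylpentanamide
Conditions: MeNH(OMe)·HCl, i-PrMgCl, THF, −20 to 0 °C
Reagents that add atoms: N,O-dimethylhydroxylamine hydrochloride, CNOC.Cl
Why: Weinreb amide formation by magnesium-amide aminolysis of the ester, with the hydroxyl and alkyne tolerated as their magnesium salts.

Step 5
Reactants: 8 2-methylbut-1-en-3-yne
Product: 10 (1E)-1-iodo-3-methylbuta-1,3-diene, via dienylzirconocene chloride 9 (not isolated)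
Conditions: Cp2Zr(H)Cl, THF, rt; then iodine, 0 °C, dark
Reagents that add atoms: iodine, I-I
Why: Hydrozirconation adds Zr–H syn across the terminal alkyne with zirconium on the terminal carbon, and iodinolysis with retention should give the E iododiene.

Step 6
Reactants: 7 (3R)-3-ethynyl-5-hydroxy-N-methoxy-N-methylpentanamide; 10 (1E)-1-iodo-3-methylbuta-1,3-diene
Product: 12 (3R)-5-hydroxy-N-methoxy-N-methyl-3-[(2E,4E)-6-methylhepta-2,4,6-trien-2-yl]pentanamide, via alkenylalane 11 (not isolated)
Conditions: AlMe3, Cp2ZrCl2 (25 mol%), ClCH2CH2Cl, rt; then 10, Pd(PPh3)4 (5 mol%), ZnCl2 (cat.), THF, rt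
Reagents that add atoms: trimethylaluminium, C[Al](C)C
Why: Zirconium-catalysed methylalumination (Negishi carboalumination) adds methyl and aluminium syn with methyl on the internal carbon, and the Negishi coupling proceeds with retention at both partners, so both new alkenes should be E.

Step 7
Reactants: 12 (3R)-5-hydroxy-N-methoxy-N-methyl-3-[(2E,4E)-6-methylhepta-2,4,6-trien-2-yl]pentanamide
Product: 13 (3R)-N-methoxy-N-methyl-3-[(2E,4E)-6-methylhepta-2,4,6-trien-2-yl]-5-oxopentanamide
Conditions: Dess–Martin periodinane, NaHCO3, CH2Cl2, 0 °C, dark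
Reagents that add atoms: none
Why: Buffered Dess–Martin oxidation of the primary alcohol stops at the aldehyde and leaves triene and amide alone.

Step 8
Reactants: 13 (3R)-N-methoxy-N-methyl-3-[(2E,4E)-6-methylhepta-2,4,6-trien-2-yl]-5-oxopentanamide; 14 3-(triphenylphosphoranylidene)butan-2-one
Product: 15 (3R,5E)-N-methoxy-N,6-dimethyl-3-[(2E,4E)-6-methylhepta-2,4,6-trien-2-yl]-7-oxooct-5-enamide
Conditions: toluene, 80 °C
Reagents that add atoms: none
Why: Wittig olefination with the stabilised ylide is selective for the aldehyde over the amide and should give the E enone that carries C10, C14, C1 and C2.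

Step 9
Reactants: 15 (3R,5E)-N-methoxy-N,6-dimethyl-3-[(2E,4E)-6-methylhepta-2,4,6-trien-2-yl]-7-oxooct-5-enamide
Product: 16 (3R)-N-methoxy-N,6-dimethyl-3-[(2E,4E)-6-methylhepta-2,4,6-trien-2-yl]-7-[(triethylsilyl)oxy]oct-6-enamide (mixture of enol ether isomers)
Conditions: [(Ph3P)CuH]6, Et3SiCl, toluene/THF, −40 to 0 °C
Reagents that add atoms: chlorotriethylsilane, CC[Si](Cl)(CC)CC
Why: Copper hydride conjugate reduction with in situ silylation of the enolate fixes the enolate regiochemistry at C10 as the tetrasubstituted silyl enol ether; the unactivated triene and the Weinreb amide should be inert to this soft hydride.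

Step 10
Reactants: 16 (3R)-N-methoxy-N,6-dimethyl-3-[(2E,4E)-6-methylhepta-2,4,6-trien-2-yl]-7-[(triethylsilyl)oxy]oct-6-enamide; 17 2-bromoprop-2-en-1-ol
Product: 19 (5R)-2-(hydroxymethyl)-8-methyl-5-[(2E,4E)-6-methylhepta-2,4,6-trien-2-yl]-9-[(triethylsilyl)oxy]deca-1,8-dien-3-one, via dilithio allyl alkoxide 18 (not isolated)
Conditions: 17, t-BuLi (3 equiv), Et2O, −78 to 0 °C; then 16, THF, −78 °C; aq. NH4Cl
Reagents that add atoms: none
Why: The 2-lithioallyl alkoxide adds once to the Weinreb amide (stable chelated tetrahedral intermediate) and gives the α-methylene ketone on work-up, while the silyl enol ether masks the C1 ketone.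

Step 11
Reactants: 19 (5R)-2-(hydroxymethyl)-8-methyl-5-[(2E,4E)-6-methylhepta-2,4,6-trien-2-yl]-9-[(triethylsilyl)oxy]deca-1,8-dien-3-one
Product: 20 (5R)-2-(bromomethyl)-8-methyl-5-[(2E,4E)-6-methylhepta-2,4,6-trien-2-yl]-9-[(triethylsilyl)oxy]deca-1,8-dien-3-one
Conditions: CBr4, PPh3, 2,6-lutidine, CH2Cl2, −20 °C
Reagents that add atoms: carbon tetrabromide, BrC(Br)(Br)Br
Why: Appel bromination of the primary allylic alcohol under buffered conditions should give the 2-(bromomethyl)enone, which is used at once.

Step 12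
Reactants: 20 (5R)-2-(bromomethyl)-8-methyl-5-[(2E,4E)-6-methylhepta-2,4,6-trien-2-yl]-9-[(triethylsilyl)oxy]deca-1,8-dien-3-one
Product: 24 (4aR,6R,8aR)-4a-hydroxy-8a-methyl-4-methylidene-6-[(2E,4E)-6-methylhepta-2,4,6-trien-2-yl]octahydronaphthalen-1(2H)-one, via C10 enolate 21 (not isolated), via ring B aldolate 22 (not isolated), via C2 enolate 23 (not isolated)
Conditions: (Me2N)3S+ Me3SiF2− (1.05 equiv), THF (0.005 M), −78 to 0 °C; aq. NH4Cl
Reagents that add atoms: none
Why: Fluoride attacks silicon and frees the regiodefined tetrasubstituted C10 enolate 21, which adds to the C5 ketone (ring B, 6-(enolexo)-exo-trig aldol); the tertiary alkoxide 22 then takes a proton from the C2 methyl through a six-membered array, and the C2 enolate 23 displaces bromide at C3 (ring A, 6-(enolendo)-exo-tet C-alkylation; attack at C15 in the SN2′ sense gives the same product). The closest known reaction types are the aldol and C-alkylation reactions of fluoride-generated enolates from silyl enol ethers and the α,α′-annulation of ketones with 2-(bromomethyl)acrylate-type 1,3-dielectrophiles. The aldol is reversible and the alkylation is not, so C5 and C10 are set by the ring-closing transition state: the ketol with the acetyl group and the C4 arm both equatorial on the ring B chair (hydroxyl and methyl trans-diaxial) closes through an unstrained trans-decalin chair, and the bulky C7 trienyl group, which stays equatorial, fixes which enantiomeric face pair this is, so 5α-OH and 10β-CH3 should result. The step needs regiocontrol of enolisation, secured by the silyl enol ether and the absence of any external base at −78 °C so that C6 is not deprotonated; C- over O-alkylation, favoured by the soft allylic bromide and the enolendo geometry; and ring closure over oligomerisation, secured by high dilution. The change is redox-neutral and leaves only volatile silyl fluorides and a sulfonium bromide.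

Step 13
Reactants: 24 (4aR,6R,8aR)-4a-hydroxy-8a-methyl-4-methylidene-6-[(2E,4E)-6-methylhepta-2,4,6-trien-2-yl]octahydronaphthalen-1(2H)-one
Product: 25 (4aR,6R,8aR)-8a-methyl-4-methylidene-6-[(2E,4E)-6-methylhepta-2,4,6-trien-2-yl]-4a-[(triethylsilyl)oxy]octahydronaphthalen-1(2H)-one
Conditions: Et3SiOTf, 2,6-lutidine, CH2Cl2, −78 °C
Reagents that add atoms: triethylsilyl trifluoromethanesulfonate, CC[Si](CC)(CC)OS(=O)(=O)C(F)(F)F
Why: Silylation of the tertiary alcohol with the silyl triflate at low temperature is faster than enol silylation of the ketone and protects the ionisable allylic carbinol for the next two steps.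

Step 14
Reactants: 25 (4aR,6R,8aR)-8a-methyl-4-methylidene-6-[(2E,4E)-6-methylhepta-2,4,6-trien-2-yl]-4a-[(triethylsilyl)oxy]octahydronaphthalen-1(2H)-one
Product: 26 (1S,4aR,6R,8aS)-8a-methyl-4-methylidene-6-[(2E,4E)-6-methylhepta-2,4,6-trien-2-yl]-4a-[(triethylsilyl)oxy]decahydronaphthalen-1-ol (axial 1α-OH)
Conditions: LiBH(s-Bu)3, THF, −78 °C; aq. NH4Cl
Reagents that add atoms: none
Why: The bulky borohydride attacks the C1 ketone from the β face (equatorial attack) because the α face is blocked by the syn-axial C5 silyloxy group, which should give the axial 1α alcohol.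

Step 15
Reactants: 26 (1S,4aR,6R,8aS)-8a-methyl-4-methylidene-6-[(2E,4E)-6-methylhepta-2,4,6-trien-2-yl]-4a-[(triethylsilyl)oxy]decahydronaphthalen-1-ol
Product: 27 {[(1R,4aR,6R,8aR)-1-bromo-8a-methyl-4-methylidene-6-[(2E,4E)-6-methylhepta-2,4,6-trien-2-yl]octahydronaphthalen-4a(2H)-yl]oxy}triethylsilane (equatorial 1β-Br)
Conditions: CBr4, PPh3, 2,6-lutidine, toluene, 60 °C, dark
Reagents that add atoms: carbon tetrabromide, BrC(Br)(Br)Br
Why: Appel reaction: bromide displaces the alkoxyphosphonium group from the β face with inversion (SN2), turning the axial 1α alcohol into the equatorial 1β bromide; the centre is neopentyl-type, so this is the most demanding substitution of the route.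

Step 16
Reactants: 27 {[(1R,4aR,6R,8aR)-1-bromo-8a-methyl-4-methylidene-6-[(2E,4E)-6-methylhepta-2,4,6-trien-2-yl]octahydronaphthalen-4a(2H)-yl]oxy}triethylsilane
Product: 28 (1R,4aR,6R,8aR)-1-bromo-8a-methyl-4-methylidene-6-[(2E,4E)-6-methylhepta-2,4,6-trien-2-yl]octahydronaphthalen-4a(2H)-ol
Conditions: HF·pyridine, pyridine, THF, 0 °C
Reagents that add atoms: none
Why: Buffered acidic desilylation frees the tertiary alcohol without forming the C5 alkoxide, which would undergo Grob fragmentation (C1–Br is antiperiplanar to C5–C10).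

**Compound list**

1 | 5,6-dihydro-2H-pyran-2-one | O=C1C=CCCO1 | starting material
2 | potassium trifluoro(vinyl)borate | C=C[B-](F)(F)F.[K+] | starting material
3 | (4R)-4-ethenyloxan-2-one | C=C[C@@H]1CCOC(=O)C1 | intermediate
4 | (4R)-2-oxooxane-4-carbaldehyde | O=C[C@@H]1CCOC(=O)C1 | intermediate
5 | (4R)-4-ethynyloxan-2-one | C#C[C@@H]1CCOC(=O)C1 | intermediate
6 | methyl (3R)-3-ethynyl-5-hydroxypentanoate | C#C[C@@H](CC(=O)OC)CCO | intermediate
7 | (3R)-3-ethynyl-5-hydroxy-N-methoxy-N-methylpentanamide | C#C[C@@H](CC(=O)N(C)OC)CCO | intermediate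
8 | 2-methylbut-1-en-3-yne | C=C(C)C#C | starting material
9 | chlorobis(cyclopentadienyl)[(1E)-3-methylbuta-1,3-dien-1-yl]zirconium | C=C(C)/C=C/[Zr](Cl)(C1C=CC=C1)C1C=CC=C1 | intermediate
10 | (1E)-1-iodo-3-methylbuta-1,3-diene | C=C(C)/C=C/I | intermediate
11 | E alkenyl(dimethyl)alane of 7 (Al on C12, new methyl on C11, hydroxyl as its dimethylaluminium alkoxide) | C[Al](C)/C=C(\C)[C@@H](CC(=O)N(C)OC)CCO[Al](C)C | intermediate
12 | (3R)-5-hydroxy-N-methoxy-N-methyl-3-[(2E,4E)-6-methylhepta-2,4,6-trien-2-yl]pentanamide | C=C(C)/C=C/C=C(\C)[C@@H](CC(=O)N(C)OC)CCO | intermediate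
13 | (3R)-N-methoxy-N-methyl-3-[(2E,4E)-6-methylhepta-2,4,6-trien-2-yl]-5-oxopentanamide | C=C(C)/C=C/C=C(\C)[C@@H](CC(=O)N(C)OC)CC=O | intermediate
14 | 3-(triphenylphosphoranylidene)butan-2-one | CC(=O)C(C)=P(c1ccccc1)(c1ccccc1)c1ccccc1 | starting material
15 | (3R,5E)-N-methoxy-N,6-dimethyl-3-[(2E,4E)-6-methylhepta-2,4,6-trien-2-yl]-7-oxooct-5-enamide | C=C(C)/C=C/C=C(\C)[C@@H](CC(=O)N(C)OC)C/C=C(\C)C(C)=O | intermediate
16 | (3R)-N-methoxy-N,6-dimethyl-3-[(2E,4E)-6-methylhepta-2,4,6-trien-2-yl]-7-[(triethylsilyl)oxy]oct-6-enamide (enol ether isomers) | C=C(C)/C=C/C=C(\C)[C@@H](CC(=O)N(C)OC)CCC(C)=C(C)O[Si](CC)(CC)CC | intermediate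
17 | 2-bromoprop-2-en-1-ol | OCC(Br)=C | starting material
18 | lithium 2-lithioprop-2-en-1-olate | [Li]OCC([Li])=C | intermediate
19 | (5R)-2-(hydroxymethyl)-8-methyl-5-[(2E,4E)-6-methylhepta-2,4,6-trien-2-yl]-9-[(triethylsilyl)oxy]deca-1,8-dien-3-one | C=C(C)/C=C/C=C(\C)[C@@H](CC(=O)C(=C)CO)CCC(C)=C(C)O[Si](CC)(CC)CC | intermediate
20 | (5R)-2-(bromomethyl)-8-methyl-5-[(2E,4E)-6-methylhepta-2,4,6-trien-2-yl]-9-[(triethylsilyl)oxy]deca-1,8-dien-3-one | C=C(C)/C=C/C=C(\C)[C@@H](CC(=O)C(=C)CBr)CCC(C)=C(C)O[Si](CC)(CC)CC | intermediate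
21 | tris(dimethylamino)sulfonium C10=C1 enolate of the desilylated 20 | C=C(C)/C=C/C=C(\C)[C@@H](CC(=O)C(=C)CBr)CCC(C)=C(C)[O-].CN(C)[S+](N(C)C)N(C)C | intermediate
22 | tris(dimethylamino)sulfonium alkoxide of the ring B ketol (C5–C10 formed; acetyl and C4 arm equatorial, O and CH3 trans-diaxial, trienyl equatorial) | C=C(C)/C=C/C=C(\C)[C@@H]1CC[C@@](C)(C(C)=O)[C@]([O-])(C(=C)CBr)C1.CN(C)[S+](N(C)C)N(C)C | intermediate
23 | tris(dimethylamino)sulfonium C1=C2 enolate of the ring B ketol (proton moved from C2 to the C5 oxygen) | C=C(C)/C=C/C=C(\C)[C@@H]1CC[C@@](C)(C([O-])=C)[C@](O)(C(=C)CBr)C1.CN(C)[S+](N(C)C)N(C)C | intermediate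
24 | (4aR,6R,8aR)-4a-hydroxy-8a-methyl-4-methylidene-6-[(2E,4E)-6-methylhepta-2,4,6-trien-2-yl]octahydronaphthalen-1(2H)-one | C=C(C)/C=C/C=C(\C)[C@@H]1CC[C@@]2(C)C(=O)CCC(=C)[C@]2(O)C1 | intermediate
25 | (4aR,6R,8aR)-8a-methyl-4-methylidene-6-[(2E,4E)-6-methylhepta-2,4,6-trien-2-yl]-4a-[(triethylsilyl)oxy]octahydronaphthalen-1(2H)-one | C=C(C)/C=C/C=C(\C)[C@@H]1CC[C@@]2(C)C(=O)CCC(=C)[C@]2(O[Si](CC)(CC)CC)C1 | intermediate
26 | (1S,4aR,6R,8aS)-8a-methyl-4-methylidene-6-[(2E,4E)-6-methylhepta-2,4,6-trien-2-yl]-4a-[(triethylsilyl)oxy]decahydronaphthalen-1-ol | C=C(C)/C=C/C=C(\C)[C@@H]1CC[C@@]2(C)[C@@H](O)CCC(=C)[C@]2(O[Si](CC)(CC)CC)C1 | intermediate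
27 | {[(1R,4aR,6R,8aR)-1-bromo-8a-methyl-4-methylidene-6-[(2E,4E)-6-methylhepta-2,4,6-trien-2-yl]octahydronaphthalen-4a(2H)-yl]oxy}triethylsilane | C=C(C)/C=C/C=C(\C)[C@@H]1CC[C@@]2(C)[C@H](Br)CCC(=C)[C@]2(O[Si](CC)(CC)CC)C1 | intermediate
28 | (1R,4aR,6R,8aR)-1-bromo-8a-methyl-4-methylidene-6-[(2E,4E)-6-methylhepta-2,4,6-trien-2-yl]octahydronaphthalen-4a(2H)-ol | C=C(C)/C=C/C=C(\C)[C@@H]1CC[C@@]2(C)[C@H](Br)CCC(=C)[C@]2(O)C1 | target

**Step count and risks**

Total step count: 16. Longest linear sequence: 15 steps (steps 1–4 and 6–16; step 5 is a one-step side branch).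

Step 12 is the most exposed. The naked enolate may take a proton from C6 before it adds to C5, which would lose the regiocontrol and open the way to the wrong aldol and to O-alkylation; closure through a cis-fused ketol would erode the diastereoselectivity. The fallback separates the two bond formations and sets out from 20: BF3·OEt2 in CH2Cl2 at −78 °C should effect a Mukaiyama aldol to the ring B ketol F1, Et3SiOTf/2,6-lutidine should give its triethylsilyl ether F2, and KN(SiMe3)2 in THF at −78 °C can then form only the C2 enolate, which closes ring A by alkylation. This comes back to the route at 25.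

Step 15 may fail because elimination across C1–C2 (the axial H on C2 is antiperiplanar) or migration of the C10 methyl can outrun backside attack at the neopentyl centre. The fallback uses the syn-1,3-diol as the activating device and sets out from 26: HF·pyridine frees the diol F3, 1,1′-sulfonyldiimidazole with NaH should give the six-membered cyclic sulfate F4, LiBr in THF should open it at the secondary carbon with inversion to the lithium sulfate monoester F5, and mild acidic hydrolysis (cat. H2SO4, THF/H2O) releases the tertiary alcohol. This comes back to the route at 28.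

Step 6 may suffer from sluggish or non-regioselective carbometalation next to the coordinating amide and alkoxide, and from loss of alkene geometry or homocoupling in the one-pot coupling. The fallback replaces carboalumination by copper-catalysed methylboration and sets out from 7: CuCl (cat.), Xantphos, NaOt-Bu, B2pin2 and MeI in THF should add boron and methyl syn to give the E alkenylboronate F6, and Suzuki–Miyaura coupling with 10 (Pd(dppf)Cl2, aq. K3PO4, THF) joins the diene. This comes back to the route at 12.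

**Further compounds**

F1 | step 12 | 1-{2-(3-bromoprop-1-en-2-yl)-2-hydroxy-1-methyl-4-[(2E,4E)-6-methylhepta-2,4,6-trien-2-yl]cyclohexyl}ethan-1-one, configured as 24 at C5, C7 and C10 (ring B ketol) | C=C(C)/C=C/C=C(\C)[C@@H]1CC[C@@](C)(C(C)=O)[C@](O)(C(=C)CBr)C1
F2 | step 12 | triethylsilyl ether of F1 | C=C(C)/C=C/C=C(\C)[C@@H]1CC[C@@](C)(C(C)=O)[C@](O[Si](CC)(CC)CC)(C(=C)CBr)C1
F3 | step 15 | (1S,4aR,6R,8aS)-8a-methyl-4-methylidene-6-[(2E,4E)-6-methylhepta-2,4,6-trien-2-yl]octahydronaphthalene-1,4a(2H)-diol | C=C(C)/C=C/C=C(\C)[C@@H]1CC[C@@]2(C)[C@@H](O)CCC(=C)[C@]2(O)C1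
F4 | step 15 | cyclic sulfate of F3 bridging the C1 and C5 oxygens | C=C(C)/C=C/C=C(\C)[C@@H]1CC[C@@]2(C)[C@@H]3CCC(=C)[C@]2(OS(=O)(=O)O3)C1
F5 | step 15 | lithium salt of the C5 sulfate monoester of 28 (1β-bromide) | C=C(C)/C=C/C=C(\C)[C@@H]1CC[C@@]2(C)[C@H](Br)CCC(=C)[C@]2(OS(=O)(=O)[O-])C1.[Li+]
F6 | step 6 | (3R)-5-hydroxy-N-methoxy-N-methyl-3-[(1E)-1-(4,4,5,5-tetramethyl-1,3,2-dioxaborolan-2-yl)prop-1-en-2-yl]pentanamide | CC1(C)OB(OC1(C)C)/C=C(\C)[C@@H](CC(=O)N(C)OC)CCO
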